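## The problem

The target, 3,4,5-tribromo-2-(3,5-dibromo-2-methoxyphenoxy)phenol 13, is a pentabrominated diaryl ether without a stereocentre, so the whole task is regiochemical. Ring A (C1 to C6) carries OMe at C1, Br at C2 and C4, H at C3 and C5 and the ether oxygen at C6, and ring B carries the ether oxygen at C1', a free OH at C2', H at C3' and Br at C4', C5' and C6'. The ether oxygen is thus flanked by OMe on ring A and by Br and OH on ring B, so a direct C–O coupling would join a 2,6-disubstituted phenol to an ortho-substituted arene, and an Ullmann coupling with CuI or a Buchwald–Hartwig coupling with Pd(OAc)2 would meet five C–Br bonds besides the intended site. The same C–Br bonds exclude alkyllithium bases, dissolving metals and hydrogenolysis. The ring B phenol needs a protecting group that can be removed without touching the ring A methyl ether. Bromination of a preformed diaryl ether is not reliable for ring A, because its bromines sit ortho and para to the methoxy carbon while the aryloxy group directs to its own para position. The enabling feature is that C1 to C5 of ring A (OMe, Br, H, Br, H) reproduce C2 to C6 of O-methylated 3,5-dibromo-2-pyrone. Only C6 with its aryloxy group is missing, and it sits exactly where the pyrone ring oxygen is.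

## Retrosynthesis

**Target 13 to ether 12.** The O–H of ring B is masked as an isopropyl ether, giving 12. Isopropyl survives bromination under buffered conditions, NaH, the ylide chemistry and the silylamide base, and BCl3 removes it while leaving an aryl methyl ether. A benzyl group would invite hydrogenolysis next to five C–Br bonds, and an acetal or silyl group would not survive the bromination or the phenoxide steps.

**Ether 12 to pyrylium salt 3 and ylide 10.** Two bonds of ring A are cut, C5–C6 and C1–C6, so that C6 leaves with its aryloxy group as the carbon of ylide 10 and C1 to C5 remain as 3,5-dibromo-2-methoxypyrylium tetrafluoroborate 3. The neighbouring cut, the C6–O bond, would be a hindered diaryl ether coupling with a chemoselectivity problem among the C–Br bonds. Here the aryl C–O bond of ring A is never made on an arene. Both precursors are small and carry every substituent of the product. The forward reaction has to add the ylide to an alpha carbon of 3, open the pyran to the open-chain ylide 11, and close by olefination of the ester carbonyl instead of acylation.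

**Salt 3 to pyrone 2 to coumalic acid 1.** The O–CH3 bond of 3 is cut to 3,5-dibromo-2H-pyran-2-one 2, which is O-alkylated at the lactone carbonyl. The two C–Br bonds of 2 go back to coumalic acid 1. One bromine replaces the carboxyl group at C5 and the other enters at C3, the two nucleophilic positions of the pyrone.

**Ylide 10 to phosphonium salt 9 to chloromethyl ether 7 and triphenylphosphine 8.** The ylide is the conjugate base of phosphonium chloride 9. The P–C bond of 9 is cut to chloromethyl ether 7 and triphenylphosphine 8, a plain quaternisation.

**Chloromethyl ether 7 to phenol 5 and bromochloromethane 6.** The O–CH2 bond is cut. The oxygen that ends as the diaryl ether oxygen is thus attached to the future C6 of ring A by SN2 at an sp3 carbon, which is insensitive to the two ortho substituents of 5 in a way that aryl C–O coupling is not. The forward step must stop at monosubstitution of 6.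

**Phenol 5 to 2-isopropoxyphenol 4.** Three C–Br bonds are cut. The free hydroxyl directs to its para and ortho positions and the isopropoxy group to its para position, which is the pattern of ring B. The position next to the isopropoxy group must stay free.

## Roads not taken

Alternative 1: Ring A is cut at C1–C2 and C2–C3, so that C2 enters with its bromine as dibromocarbene. Phenol 5 would first be O-alkylated to give the ketone 2-(2,3,4-tribromo-6-isopropoxyphenoxy)cyclopentan-1-one A1. Ketone A1 would be converted into its less substituted trimethylsilyl enol ether A2. Carbene addition to A2 with opening of the dibromocyclopropane would give racemic 2-bromo-6-(2,3,4-tribromo-6-isopropoxyphenoxy)cyclohex-2-en-1-one A3.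
- Merits: every step has close precedent, and C2 arrives with its bromine.
- Weak points: enolisation of A1 must go away from the oxygen-bearing carbon, so that A2 forms and not its regioisomer. A3 is one oxidation level below a phenol. It must then be dehydrogenated, brominated at C4 and O-methylated before deprotection. The C4 bromination should be clean, since it is para to the new hydroxyl with both ortho positions occupied.
- Comparison: this road is clearly better in precedent. It is roughly twice as long from 5 and carries the brominated ring B through an oxidation and a bromination. The chosen plan sets against it a ring A that arrives fully substituted and aromatic in one convergent step.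

Alternative 2: Ring A is cut at C2–C3 and C5–C6. 1-(2,3,4-Tribromo-6-isopropoxyphenoxy)propan-2-one A4, one step from 5, would condense at both alpha carbons with 2-bromomalonaldehyde A5 and close by aldol condensation to 4-bromo-2-(2,3,4-tribromo-6-isopropoxyphenoxy)phenol A6.
- Merits: the arene forms at the right oxidation level and C4 brings its bromine. In A6 the second bromine can only enter ortho to the free hydroxyl, because the para position is blocked. With bromination, methylation and deprotection after A6, the length is within one step of the chosen route.
- Weak points: this condensation is established for ketones activated on both sides. In A4 one nucleophilic carbon is a plain methyl group and the other an oxygen-substituted methylene, A5 is an acidic enol that is deactivated by base, and A4 can self-condense.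
- Comparison: in length this road is nearly equal, and in reaction type it is nearer to known chemistry. The chosen plan sets against it that no bromination or methylation is done on the assembled diaryl ether, and that both its fragments come from routine steps, so the uncertainty is confined to one step.

Alternative 3: Ring A is cut at C1–C6 and C4–C5. 3-Hydroxy-2H-pyran-2-one A7 and 1,2,3-tribromo-4-{[1-(benzenesulfonyl)ethenyl]oxy}-5-isopropoxybenzene A8 would combine under Et3N in a [4+2] cycloaddition. Decarboxylation and loss of the sulfinate on heating would give 2-(2,3,4-tribromo-6-isopropoxyphenoxy)phenol A9.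
- Merits: base-promoted cycloadditions of 3-hydroxypyrones such as A7 with electron-poor alkenes are well known. The polarity of the two partners fixes the orientation, and the sulfonyl group serves as both activator and leaving group. Both ring A bromines can then be placed in one operation, ortho and para to the free hydroxyl of A9.
- Weak points: A8 needs about three steps from 5 (thioether, sulfone, methylenation). Its alkene is less electrophilic and more hindered than a simple vinyl sulfone because of the aryloxy group on the same carbon. Dibromination and methylation still follow A9.
- Comparison: the key step is safer than the one chosen here, at the price of about three more steps in the longest sequence. The chosen plan answers with brevity and with a ring A that needs no later substitution.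

Key step: step 6

Assumption: salt 3 is precipitated and used at once without purification and is treated as an isolated compound; ylides 10 and 11 are formed and consumed in the flask of step 6.

## Route

Step 1
Reactants: 1 coumalic acid (2-oxo-2H-pyran-5-carboxylic acid)
Product: 2 3,5-dibromo-2H-pyran-2-one
Conditions: NBS (2.5 equiv), LiOAc, MeCN–H2O, rt
Reagents that add atoms: N-bromosuccinimide, O=C1CCC(=O)N1Br
Why: Bromodecarboxylation: the pyrone is nucleophilic at C3 and C5, so NBS brominates C3 and attacks C5 at the carboxylate-bearing carbon, where loss of CO2 restores the pyrone (Hunsdiecker-type ipso substitution).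

Step 2
Reactants: 2 3,5-dibromo-2H-pyran-2-one
Product: 3 3,5-dibromo-2-methoxypyrylium tetrafluoroborate
Conditions: Me3OBF4 (1.2 equiv), ClCH2CH2Cl, 20 to 50 °C, Ar; precipitation with dry Et2O
Reagents that add atoms: trimethyloxonium tetrafluoroborate, C[O+](C)C.F[B-](F)(F)F
Why: O-Alkylation of the lactone carbonyl oxygen by a trialkyloxonium salt gives the aromatic 2-alkoxypyrylium ion, as known for 2-pyrones. The tetrafluoroborate ion is non-nucleophilic, so the salt can be precipitated and used directly.

Step 3
Reactants: 4 2-isopropoxyphenol
Product: 5 2,3,4-tribromo-6-isopropoxyphenol
Conditions: Br2 (3.3 equiv), NaOAc (3.5 equiv), AcOH, 20 to 50 °C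
Reagents that add atoms: bromine, BrBr
Why: Electrophilic aromatic bromination: the free hydroxyl directs to its para and ortho positions and the isopropoxy group to its para position, the orientation expected by analogy with guaiacol. The position beside the isopropoxy group stays free, and NaOAc traps HBr so that the isopropyl ether is not cleaved.

Step 4
Reactants: 5 2,3,4-tribromo-6-isopropoxyphenol; 6 bromochloromethane
Product: 7 1,2,3-tribromo-4-(chloromethoxy)-5-isopropoxybenzene
Conditions: NaH, DMF, 0 °C; then 6 (10 equiv), 0 °C to rt; non-aqueous work-up, used crude
Reagents that add atoms: none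
Why: Williamson alkylation of the phenoxide at the bromine-bearing end of bromochloromethane, bromide being the better leaving group. The large excess of 6 and the hindered, electron-poor phenoxide should suppress the second substitution to the diaryloxymethane.

Step 5
Reactants: 7 1,2,3-tribromo-4-(chloromethoxy)-5-isopropoxybenzene; 8 triphenylphosphine
Product: 9 [(2,3,4-tribromo-6-isopropoxyphenoxy)methyl]triphenylphosphonium chloride
Conditions: toluene, 100 °C; salt filtered and dried azeotropically
Reagents that add atoms: none
Why: SN2 quaternisation of triphenylphosphine by the alpha-chloro ether is the standard route to aryloxymethylphosphonium salts, and the salt should precipitate from toluene.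

Step 6
Reactants: 3 3,5-dibromo-2-methoxypyrylium tetrafluoroborate; 9 [(2,3,4-tribromo-6-isopropoxyphenoxy)methyl]triphenylphosphonium chloride
Product: 12 1,2,3-tribromo-4-(3,5-dibromo-2-methoxyphenoxy)-5-isopropoxybenzene, via phosphorus ylide 10 (not isolated), via open-chain dienoate ylide 11 (not isolated)
Conditions: 9, NaN(SiMe3)2 (1.0 equiv), THF, −78 °C; cannulated into a slurry of 3 in CH2Cl2, −78 to −20 °C; NaN(SiMe3)2 (1.0 equiv), −78 °C to rt, then 40 °C
Reagents that add atoms: none
Why: Proposed new method: ylide 10, freed from 9 by NaN(SiMe3)2, should add through carbon to the unsubstituted alpha carbon of pyrylium ion 3 (the future C5), and the 2H-pyran formed should open by a 6-pi electrocyclic reaction to a methyl dienoate whose phosphonium-bearing CH is deprotonated by the second equivalent of base to give the stabilised ylide 11. Ring A then closes by a 6-exo-trig attack of the ylide carbon (C6) on the ester carbonyl (C1), and the oxaphosphetane collapses to Ph3PO, so that the former ring oxygen leaves and the ester methoxy group remains as the C1 methyl ether. The closest known reaction types are the conversion of pyrylium salts into benzenes by phosphorus ylides or nitromethane, the opening of 2-alkoxypyrylium salts by nucleophiles, and intramolecular Wittig olefination of esters. Olefination should win over acylation because only loss of Ph3PO leads to an arene; loss of methoxide would leave a cyclohexadienone with a quaternary carbon bearing phosphorus and oxygen. Closure needs C3 and C6 on the same side of the C4–C5 double bond; the C2–C3 double bond has the required geometry from the ring, and the other can equilibrate through the delocalised ylide or through reversible pyran closure. Site selectivity rests on the substrate: the attacked alpha carbon is the only one bearing hydrogen, the gamma carbon lies between two bromine atoms, and addition at the methoxy-bearing carbon would, after opening to the aldehyde and Wittig closure, give the same arene 12. No stereocentre is formed. A silylamide base is chosen in place of alkyllithium reagents so that none of the five C–Br bonds undergoes exchange.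

Step 7
Reactants: 12 1,2,3-tribromo-4-(3,5-dibromo-2-methoxyphenoxy)-5-isopropoxybenzene
Product: 13 3,4,5-tribromo-2-(3,5-dibromo-2-methoxyphenoxy)phenol
Conditions: BCl3 (1 M in CH2Cl2), CH2Cl2, −78 to 0 °C; then H2O
Reagents that add atoms: none
Why: Lewis acid dealkylation: BCl3 cleaves secondary alkyl aryl ethers by ionisation of the O–isopropyl bond much faster than it demethylates anisoles, so the ring A methyl ether and the diaryl ether should remain.

## Compound list

1 | coumalic acid (2-oxo-2H-pyran-5-carboxylic acid) | O=C(O)C1=COC(=O)C=C1 | starting material
2 | 3,5-dibromo-2H-pyran-2-one | O=C1OC=C(Br)C=C1Br | intermediate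
3 | 3,5-dibromo-2-methoxypyrylium tetrafluoroborate | COc1[o+]cc(Br)cc1Br.F[B-](F)(F)F | intermediate
4 | 2-isopropoxyphenol | CC(C)Oc1ccccc1O | starting material
5 | 2,3,4-tribromo-6-isopropoxyphenol | CC(C)Oc1cc(Br)c(Br)c(Br)c1O | intermediate
6 | bromochloromethane | ClCBr | starting material
7 | 1,2,3-tribromo-4-(chloromethoxy)-5-isopropoxybenzene | CC(C)Oc1cc(Br)c(Br)c(Br)c1OCCl | intermediate
8 | triphenylphosphine | c1ccc(cc1)P(c1ccccc1)c1ccccc1 | starting material
9 | [(2,3,4-tribromo-6-isopropoxyphenoxy)methyl]triphenylphosphonium chloride | CC(C)Oc1cc(Br)c(Br)c(Br)c1OC[P+](c1ccccc1)(c1ccccc1)c1ccccc1.[Cl-] | intermediate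
10 | [(2,3,4-tribromo-6-isopropoxyphenoxy)methylidene]triphenylphosphorane | CC(C)Oc1cc(Br)c(Br)c(Br)c1OC=P(c1ccccc1)(c1ccccc1)c1ccccc1 | intermediate (not isolated)
11 | methyl (2E,4E)-2,4-dibromo-6-(2,3,4-tribromo-6-isopropoxyphenoxy)-6-(triphenylphosphoranylidene)hexa-2,4-dienoate (C1 and C4 on the same side of C2=C3; C3 and C6 on the same side of C4=C5) | COC(=O)/C(Br)=C\C(Br)=C/C(Oc1c(OC(C)C)cc(Br)c(Br)c1Br)=P(c1ccccc1)(c1ccccc1)c1ccccc1 | intermediate (not isolated)
12 | 1,2,3-tribromo-4-(3,5-dibromo-2-methoxyphenoxy)-5-isopropoxybenzene | COc1c(Br)cc(Br)cc1Oc1c(OC(C)C)cc(Br)c(Br)c1Br | intermediate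
13 | 3,4,5-tribromo-2-(3,5-dibromo-2-methoxyphenoxy)phenol | COc1c(Br)cc(Br)cc1Oc1c(O)cc(Br)c(Br)c1Br | target

## Step count and least certain steps

Total steps: 7. Longest linear sequence: 5 steps (4 to 5 to 7 to 9 to 12 to 13). The ring A branch from 1 has 4 steps (1 to 2 to 3 to 12 to 13).

**Step 6 (key step, proposed new method).**
- Most likely failures: methyl transfer from the O-methyl group of the pyrylium ion to the ylide carbon, which returns pyrone 2; electron transfer from the electron-rich ylide to the pyrylium ion; stalling at the stabilised open-chain ylide 11, whose attack on an ester carbonyl is slow and depends on the right alkene geometry.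
- Fallback, known chemistry, from 5 back to 12: phenol 5 would be heated with K2CO3 in DMF and commercially available 2,4-dibromo-6-fluorobenzaldehyde F1. Nucleophilic aromatic substitution of the fluorine ortho to the formyl group would give 2,4-dibromo-6-(2,3,4-tribromo-6-isopropoxyphenoxy)benzaldehyde F2. Baeyer–Villiger oxidation with mCPBA in CH2Cl2 would give 2,4-dibromo-6-(2,3,4-tribromo-6-isopropoxyphenoxy)phenyl formate F3. Methanolysis with K2CO3 in MeOH would give 2,4-dibromo-6-(2,3,4-tribromo-6-isopropoxyphenoxy)phenol F4, and methylation with MeI and K2CO3 in DMF would give 12.

**Step 2.**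
- Most likely failure: incomplete O-methylation, because two bromines lower the nucleophilicity of the carbonyl oxygen, and hydrolysis of the salt back to 2 during isolation.
- Fallback, from 2 back to 12: the salt would not be isolated. Pyrone 2 would be methylated with methyl trifluoromethanesulfonate in CH2Cl2 to 3,5-dibromo-2-methoxypyrylium trifluoromethanesulfonate F5, and this solution would be added directly to ylide 10 under the conditions of step 6, giving 12.

**Step 4.**
- Most likely failure: a second substitution at the chloromethyl ether by phenoxide, giving the diaryloxymethane, and hydrolysis of the chloromethyl ether during work-up.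
- Fallback, from 5 back to 7: the phenoxide of 5 (NaH, DMF, catalytic NaI) would be alkylated with chloromethyl methyl sulfide to 1,2,3-tribromo-5-isopropoxy-4-[(methylsulfanyl)methoxy]benzene F6. This is stable and can be purified. SO2Cl2 in CH2Cl2 at 0 °C would then convert F6 into 7 by chlorinolysis of the C–S bond.

**Step 3.**
- Most likely failure: sluggish entry of the third bromine, or entry beside the isopropoxy group instead of para to it, and acid-induced loss of the isopropyl group if HBr is not fully buffered.
- Fallback, from 4 back to 5: the order of bromination would be changed so that each stage has one director. Phenol 4 would be acetylated (Ac2O, pyridine) to 2-isopropoxyphenyl acetate F7. Bromination with Br2 and NaOAc in AcOH, now directed by the isopropoxy group alone, would give 5-bromo-2-isopropoxyphenyl acetate F8. Methanolysis (K2CO3, MeOH) would give 5-bromo-2-isopropoxyphenol F9, and two equivalents of Br2 with NaOAc in AcOH would enter ortho and para to the free hydroxyl to give 5.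

## Further compounds

F1 | step 6 | 2,4-dibromo-6-fluorobenzaldehyde | O=Cc1c(F)cc(Br)cc1Br
F2 | step 6 | 2,4-dibromo-6-(2,3,4-tribromo-6-isopropoxyphenoxy)benzaldehyde | O=Cc1c(Br)cc(Br)cc1Oc1c(OC(C)C)cc(Br)c(Br)c1Br
F3 | step 6 | 2,4-dibromo-6-(2,3,4-tribromo-6-isopropoxyphenoxy)phenyl formate | O=COc1c(Br)cc(Br)cc1Oc1c(OC(C)C)cc(Br)c(Br)c1Br
F4 | step 6 | 2,4-dibromo-6-(2,3,4-tribromo-6-isopropoxyphenoxy)phenol | Oc1c(Br)cc(Br)cc1Oc1c(OC(C)C)cc(Br)c(Br)c1Br
F5 | step 2 | 3,5-dibromo-2-methoxypyrylium trifluoromethanesulfonate | COc1[o+]cc(Br)cc1Br.[O-]S(=O)(=O)C(F)(F)F
F6 | step 4 | 1,2,3-tribromo-5-isopropoxy-4-[(methylsulfanyl)methoxy]benzene | CSCOc1c(OC(C)C)cc(Br)c(Br)c1Br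
F7 | step 3 | 2-isopropoxyphenyl acetate | CC(=O)Oc1ccccc1OC(C)C
F8 | step 3 | 5-bromo-2-isopropoxyphenyl acetate | CC(=O)Oc1cc(Br)ccc1OC(C)C
F9 | step 3 | 5-bromo-2-isopropoxyphenol | Oc1cc(Br)ccc1OC(C)C
A1 | alternative 1 | 2-(2,3,4-tribromo-6-isopropoxyphenoxy)cyclopentan-1-one (racemic) | O=C1CCCC1Oc1c(OC(C)C)cc(Br)c(Br)c1Br
A2 | alternative 1 | trimethyl{[5-(2,3,4-tribromo-6-isopropoxyphenoxy)cyclopent-1-en-1-yl]oxy}silane (racemic) | C[Si](C)(C)OC1=CCCC1Oc1c(OC(C)C)cc(Br)c(Br)c1Br
A3 | alternative 1 | 2-bromo-6-(2,3,4-tribromo-6-isopropoxyphenoxy)cyclohex-2-en-1-one (racemic) | O=C1C(Br)=CCCC1Oc1c(OC(C)C)cc(Br)c(Br)c1Br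
A4 | alternative 2 | 1-(2,3,4-tribromo-6-isopropoxyphenoxy)propan-2-one | CC(=O)COc1c(OC(C)C)cc(Br)c(Br)c1Br
A5 | alternative 2 | 2-bromomalonaldehyde | O=CC(Br)C=O
A6 | alternative 2 | 4-bromo-2-(2,3,4-tribromo-6-isopropoxyphenoxy)phenol | Oc1ccc(Br)cc1Oc1c(OC(C)C)cc(Br)c(Br)c1Br
A7 | alternative 3 | 3-hydroxy-2H-pyran-2-one | O=C1OC=CC=C1O
A8 | alternative 3 | 1,2,3-tribromo-4-{[1-(benzenesulfonyl)ethenyl]oxy}-5-isopropoxybenzene | C=C(Oc1c(OC(C)C)cc(Br)c(Br)c1Br)S(=O)(=O)c1ccccc1
A9 | alternative 3 | 2-(2,3,4-tribromo-6-isopropoxyphenoxy)phenol | Oc1ccccc1Oc1c(OC(C)C)cc(Br)c(Br)c1Br
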